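## Retrosynthetic overview

1. Target 10 ⇐ tetraol 8: both benzoates (O7 and O3) are put on last, in one regioselective operation on the unprotected tetraol.
2. 8 ⇐ ester 6: C7 is carried at the ester level and the cis-2,3-diol as an acetonide.
3. 6 ⇐ vinyl oxirane 4: the C5–OMe bond comes from opening the oxirane at its allylic carbon with net retention.
4. 4 ⇐ dienoate acetonide 3 ⇐ cis-dihydrodiol 2 ⇐ methyl benzoate 1: oxidative dearomatisation, then epoxidation of C4=C5.
5. Ring order: the six-membered carbocycle is the arene ring of 1 carried through; the dioxolane (protecting ring) is closed second; the oxirane, the single ring-forming event of the presumed biosynthesis, is closed third and opened in the next step.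

Assumption: the biosynthesis is presumed to run from a benzoate-derived arene by oxidative dearomatisation to a 2,3-dihydrodiol diene, epoxidation of its 4,5-alkene to a vinyl oxirane and opening of that oxirane at C5 by methanol; the recombinant strain E. coli JM109(pDTG601) is taken to be at hand; ring numbering throughout is C1 (carries C7), C2–C5 (oxygenated), C6 (olefinic CH), with the C2/C3 oxygens on the β face and the C4/C5 oxygens on the α face.

## Route

Step 1
Reactants: 1 methyl benzoate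
Product: 2 methyl (5S,6R)-5,6-dihydroxycyclohexa-1,3-diene-1-carboxylate
Conditions: E. coli JM109(pDTG601) whole cells (toluene dioxygenase), air, glucose feed, IPTG, mineral salts medium, pH 6.8, 30 °C; EtOAc extraction
Reagents that add atoms: dioxygen, O=O
Why: Enzymatic arene cis-dihydroxylation (Rieske dioxygenase) is the laboratory counterpart of the oxidative dearomatisation of the benzoate ring, adding both oxygens of O2 to the 2,3-bond from one face so that C2 (R) and C3 (S in 2) are set in one catalyst-controlled step.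

Step 2
Reactants: 2 methyl (5S,6R)-5,6-dihydroxycyclohexa-1,3-diene-1-carboxylate
Product: 3 methyl (3aR,7aS)-2,2-dimethyl-3a,7a-dihydro-1,3-benzodioxole-4-carboxylate
Conditions: 2,2-dimethoxypropane, p-TsOH·H2O (cat.), acetone, 0 → 23 °C; used at once
Reagents that add atoms: 2,2-dimethoxypropane, COC(C)(C)OC
Why: Acid-catalysed transacetalisation (isopropylidene acetal formation) closes a cis-fused dioxolane over O2/O3 without touching C2 or C3, which blocks the β face for the coming epoxidation and stops the dienediol from aromatising.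

Step 3
Reactants: 3 methyl (3aR,7aS)-2,2-dimethyl-3a,7a-dihydro-1,3-benzodioxole-4-carboxylate
Product: 4 methyl (3aR,6R,7R,7aR)-6,7-epoxy-2,2-dimethyl-3a,6,7,7a-tetrahydro-1,3-benzodioxole-4-carboxylate (oxirane anti to the dioxolane)
Conditions: m-CPBA (1.2 equiv), CH2Cl2, 0 → 23 °C
Reagents that add atoms: 3-chloroperoxybenzoic acid, O=C(OO)c1cccc(Cl)c1
Why: Prilezhaev epoxidation by the electrophilic peracid takes the electron-richer γ,δ-alkene C4=C5 of the dienoate rather than the ester-conjugated C1=C6 and approaches anti to the dioxolane, so the oxirane oxygen and with it C4 and C5 are set on the α face, as in the presumed biosynthetic vinyl oxirane.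

Step 4
Reactants: 4 methyl (3aR,6R,7R,7aR)-6,7-epoxy-2,2-dimethyl-3a,6,7,7a-tetrahydro-1,3-benzodioxole-4-carboxylate
Product: 6 methyl (3aR,6R,7R,7aS)-7-hydroxy-6-methoxy-2,2-dimethyl-3a,6,7,7a-tetrahydro-1,3-benzodioxole-4-carboxylate, via borate ester 5 (not isolated)
Conditions: Pd(PPh3)4 (5 mol %), B(OMe)3 (1.5 equiv), THF, 23 °C; then H2O, NaHCO3 work-up
Reagents that add atoms: trimethyl borate, COB(OC)OC
Why: Tsuji–Trost-type allylic substitution of a γ,δ-epoxy-α,β-unsaturated ester, in which zerovalent palladium opens the oxirane at C5 with inversion, the C4 alkoxide binds the borate and the resulting ate complex hands methoxide to C5 on the face away from palladium (second inversion), so that OMe ends on the α face cis to the C4 hydroxyl with net retention.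

Step 5
Reactants: 6 methyl (3aR,6R,7R,7aS)-7-hydroxy-6-methoxy-2,2-dimethyl-3a,6,7,7a-tetrahydro-1,3-benzodioxole-4-carboxylate
Product: 8 (1S,2R,3R,6R)-4-(hydroxymethyl)-6-methoxycyclohex-4-ene-1,2,3-triol, via diol acetonide 7 (not isolated)
Conditions: i-Bu2AlH (3.5 equiv), CH2Cl2, −78 → 0 °C; then MeOH, 1 M aq. HCl, THF, 23 °C
Reagents that add atoms: none
Why: 1,2-Hydride reduction of the conjugated ester by the aluminium hydride gives the allylic alcohol without touching any stereocentre, and acid-catalysed acetal hydrolysis in the same flask then frees the cis-2,3-diol.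

Step 6
Reactants: 8 (1S,2R,3R,6R)-4-(hydroxymethyl)-6-methoxycyclohex-4-ene-1,2,3-triol
Product: 10 [(3R,4R,5R,6R)-5-(benzoyloxy)-4,6-dihydroxy-3-methoxycyclohex-1-en-1-yl]methyl benzoate, via 7-O-monobenzoate 9 (not isolated)
Conditions: Ph2BOCH2CH2NH2 (2-aminoethyl diphenylborinate, 10 mol %), i-Pr2NEt (2.5 equiv), BzCl (2 × 1.05 equiv), MeCN, −20 → 23 °C; pH 4 buffer work-up
Reagents that add atoms: benzoyl chloride, O=C(Cl)c1ccccc1
Why: Borinic acid-catalysed regioselective acylation, in which the diphenylborinate binds first the 1,3-diol O7/O2 and then the cis-1,2-diol O2/O3 and each time activates the less hindered oxygen (primary O7, then equatorial O3, the pattern of the 3,6-di-O-benzoylation of α-galactopyranosides), while the unbound O4 and the pseudoaxial allylic O2 stay free and no stereocentre is touched.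

## Compound list

1 | methyl benzoate | COC(=O)c1ccccc1 | starting material
2 | methyl (5S,6R)-5,6-dihydroxycyclohexa-1,3-diene-1-carboxylate | COC(=O)C1=CC=C[C@H](O)[C@@H]1O | intermediate
3 | methyl (3aR,7aS)-2,2-dimethyl-3a,7a-dihydro-1,3-benzodioxole-4-carboxylate | COC(=O)C1=CC=C[C@@H]2OC(C)(C)O[C@H]12 | intermediate
4 | methyl (3aR,6R,7R,7aR)-6,7-epoxy-2,2-dimethyl-3a,6,7,7a-tetrahydro-1,3-benzodioxole-4-carboxylate (oxirane anti to the dioxolane) | COC(=O)C1=C[C@H]3O[C@H]3[C@@H]2OC(C)(C)O[C@H]12 | intermediate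
5 | methyl (3aR,6R,7R,7aS)-7-[(dimethoxyboranyl)oxy]-6-methoxy-2,2-dimethyl-3a,6,7,7a-tetrahydro-1,3-benzodioxole-4-carboxylate (borate ester of 6, formed in the flask) | CO[C@@H]1C=C(C(=O)OC)[C@H]2OC(C)(C)O[C@H]2[C@@H]1OB(OC)OC | intermediate
6 | methyl (3aR,6R,7R,7aS)-7-hydroxy-6-methoxy-2,2-dimethyl-3a,6,7,7a-tetrahydro-1,3-benzodioxole-4-carboxylate | CO[C@@H]1C=C(C(=O)OC)[C@H]2OC(C)(C)O[C@H]2[C@@H]1O | intermediate
7 | (3aS,4R,5R,7aR)-7-(hydroxymethyl)-5-methoxy-2,2-dimethyl-3a,4,5,7a-tetrahydro-1,3-benzodioxol-4-ol (diol acetonide, formed in the flask) | CO[C@@H]1C=C(CO)[C@H]2OC(C)(C)O[C@H]2[C@@H]1O | intermediate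
8 | (1S,2R,3R,6R)-4-(hydroxymethyl)-6-methoxycyclohex-4-ene-1,2,3-triol | CO[C@@H]1C=C(CO)[C@@H](O)[C@@H](O)[C@@H]1O | intermediate
9 | [(3R,4S,5R,6R)-4,5,6-trihydroxy-3-methoxycyclohex-1-en-1-yl]methyl benzoate (7-O-monobenzoate, formed in the flask) | CO[C@@H]1C=C(COC(=O)c2ccccc2)[C@@H](O)[C@@H](O)[C@@H]1O | intermediate
10 | [(3R,4R,5R,6R)-5-(benzoyloxy)-4,6-dihydroxy-3-methoxycyclohex-1-en-1-yl]methyl benzoate | CO[C@@H]1C=C(COC(=O)c2ccccc2)[C@@H](O)[C@@H](OC(=O)c2ccccc2)[C@@H]1O | target

## Step count and risks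

Total steps: 6. Longest linear sequence: 6.

**Most likely to fail, first: step 4.** Palladium must approach the face that carries the dioxolane, and methoxide could be delivered at C1 or from the wrong face. The fallback sets the cis C4/C5 pair by a relay that needs no palladium. It sets out from diene acetonide 3. NBS in wet THF at 0 °C adds bromine anti to the dioxolane and water at the allylic carbon, giving methyl (3aR,6S,7R,7aR)-7-bromo-6-hydroxy-2,2-dimethyl-3a,6,7,7a-tetrahydro-1,3-benzodioxole-4-carboxylate F1. K2CO3 closes it to the oxirane on the dioxolane face, methyl (3aR,6S,7S,7aR)-6,7-epoxy-2,2-dimethyl-3a,6,7,7a-tetrahydro-1,3-benzodioxole-4-carboxylate F2. MeOH with BF3·OEt2 at −20 °C opens F2 at the allylic C5 with inversion to methyl (3aR,6R,7S,7aS)-7-hydroxy-6-methoxy-2,2-dimethyl-3a,6,7,7a-tetrahydro-1,3-benzodioxole-4-carboxylate F3, which has C5 correct and C4 epimeric. A Mitsunobu reaction (4-nitrobenzoic acid, PPh3, DIAD, toluene) inverts C4 to methyl (3aR,6R,7R,7aR)-6-methoxy-2,2-dimethyl-7-[(4-nitrobenzoyl)oxy]-3a,6,7,7a-tetrahydro-1,3-benzodioxole-4-carboxylate F4. K2CO3 in MeOH at 0 °C removes the nitrobenzoate, and the route is rejoined at methoxy alcohol 6.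

**Second: step 6.** Benzoylation could also reach O4 or give O2/O3 mixtures. The fallback replaces reagent control by a protecting-group relay. It sets out from methoxy alcohol 6, whose only free hydroxyl (O4) is masked with 4-methoxybenzyl trichloroacetimidate and La(OTf)3 (cat.) in toluene to give methyl (3aR,6R,7R,7aR)-6-methoxy-7-[(4-methoxybenzyl)oxy]-2,2-dimethyl-3a,6,7,7a-tetrahydro-1,3-benzodioxole-4-carboxylate F6. i-Bu2AlH with a Rochelle-salt work-up gives [(3aR,6R,7R,7aR)-6-methoxy-7-[(4-methoxybenzyl)oxy]-2,2-dimethyl-3a,6,7,7a-tetrahydro-1,3-benzodioxol-4-yl]methanol F7. 80% aqueous AcOH at 40 °C gives (1R,2R,5R,6S)-3-(hydroxymethyl)-5-methoxy-6-[(4-methoxybenzyl)oxy]cyclohex-3-ene-1,2-diol F8, in which the only secondary hydroxyls left are the cis-2,3 pair. The borinate-catalysed benzoylation (BzCl, 2.1 equiv) then gives [(3R,4R,5R,6R)-5-(benzoyloxy)-6-hydroxy-3-methoxy-4-[(4-methoxybenzyl)oxy]cyclohex-1-en-1-yl]methyl benzoate F9. DDQ in wet CH2Cl2 at 0 °C removes the ether, and the route is rejoined at target 10.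

**Third: step 5.** The aqueous acid may ionise the allylic ether, and the very polar tetraol may be lost in the aluminium salts. The fallback changes the order of events so that no free tetraol is handled. The reduction is stopped with a Rochelle-salt work-up at diol acetonide 7, from which the fallback sets out. BzCl (1.05 equiv) with 2,4,6-collidine in CH2Cl2 at −40 °C esterifies only the primary allylic hydroxyl, giving [(3aR,6R,7R,7aS)-7-hydroxy-6-methoxy-2,2-dimethyl-3a,6,7,7a-tetrahydro-1,3-benzodioxol-4-yl]methyl benzoate F5. 80% aqueous AcOH at 40 °C removes the acetonide, and the route is rejoined at monobenzoate 9, which needs only the second, borinate-directed benzoylation of step 6 to reach 10.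

## Further compounds

F1 | step 4 | methyl (3aR,6S,7R,7aR)-7-bromo-6-hydroxy-2,2-dimethyl-3a,6,7,7a-tetrahydro-1,3-benzodioxole-4-carboxylate | O[C@H]1C=C(C(=O)OC)[C@H]2OC(C)(C)O[C@H]2[C@@H]1Br
F2 | step 4 | methyl (3aR,6S,7S,7aR)-6,7-epoxy-2,2-dimethyl-3a,6,7,7a-tetrahydro-1,3-benzodioxole-4-carboxylate (oxirane syn to the dioxolane) | COC(=O)C1=C[C@@H]3O[C@@H]3[C@@H]2OC(C)(C)O[C@H]12
F3 | step 4 | methyl (3aR,6R,7S,7aS)-7-hydroxy-6-methoxy-2,2-dimethyl-3a,6,7,7a-tetrahydro-1,3-benzodioxole-4-carboxylate | CO[C@@H]1C=C(C(=O)OC)[C@H]2OC(C)(C)O[C@H]2[C@H]1O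
F4 | step 4 | methyl (3aR,6R,7R,7aR)-6-methoxy-2,2-dimethyl-7-[(4-nitrobenzoyl)oxy]-3a,6,7,7a-tetrahydro-1,3-benzodioxole-4-carboxylate | CO[C@@H]1C=C(C(=O)OC)[C@H]2OC(C)(C)O[C@H]2[C@@H]1OC(=O)c3ccc(cc3)[N+](=O)[O-]
F5 | step 5 | [(3aR,6R,7R,7aS)-7-hydroxy-6-methoxy-2,2-dimethyl-3a,6,7,7a-tetrahydro-1,3-benzodioxol-4-yl]methyl benzoate | CO[C@@H]1C=C(COC(=O)c3ccccc3)[C@H]2OC(C)(C)O[C@H]2[C@@H]1O
F6 | step 6 | methyl (3aR,6R,7R,7aR)-6-methoxy-7-[(4-methoxybenzyl)oxy]-2,2-dimethyl-3a,6,7,7a-tetrahydro-1,3-benzodioxole-4-carboxylate | CO[C@@H]1C=C(C(=O)OC)[C@H]2OC(C)(C)O[C@H]2[C@@H]1OCc3ccc(OC)cc3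
F7 | step 6 | [(3aR,6R,7R,7aR)-6-methoxy-7-[(4-methoxybenzyl)oxy]-2,2-dimethyl-3a,6,7,7a-tetrahydro-1,3-benzodioxol-4-yl]methanol | CO[C@@H]1C=C(CO)[C@H]2OC(C)(C)O[C@H]2[C@@H]1OCc3ccc(OC)cc3
F8 | step 6 | (1R,2R,5R,6S)-3-(hydroxymethyl)-5-methoxy-6-[(4-methoxybenzyl)oxy]cyclohex-3-ene-1,2-diol | CO[C@@H]1C=C(CO)[C@@H](O)[C@@H](O)[C@@H]1OCc2ccc(OC)cc2
F9 | step 6 | [(3R,4R,5R,6R)-5-(benzoyloxy)-6-hydroxy-3-methoxy-4-[(4-methoxybenzyl)oxy]cyclohex-1-en-1-yl]methyl benzoate | CO[C@@H]1C=C(COC(=O)c2ccccc2)[C@@H](O)[C@@H](OC(=O)c2ccccc2)[C@@H]1OCc2ccc(OC)cc2
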